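**Retrosynthetic overview**

- The target is a C2-symmetric 3,3''-biflavanone, reached by global O-debenzylation of its 7,7''-dibenzyl ether.
- The C3–C3'' bond is the only link between the two pyranone (C) rings. It is the central bond of a 1,4-diketone, C4(=O)–C3–C3''–C4''(=O), so it is cut by an oxidative union of two enolate carbons of like polarity, held together on a temporary Me2Si tether.
- The feature that makes this possible: C3 and C3'' are the α-carbons of two identical C-ring ketones, and each sits next to a C2 stereocentre carrying a 4-methoxyphenyl group. One (2S)-flavanone therefore supplies both halves, and the C2 aryl groups set both new centres 2,3-trans.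
- The (2S)-flavanone comes from an enantioselective Pd-catalysed conjugate addition of 4-methoxyphenylboronic acid to a 7-benzyloxy-5-methoxychromone, which fixes C2 and attaches the B ring.
- The chromone comes from 2',4',6'-trihydroxyacetophenone. Ring order: A ring purchased, C ring closed in step 3, B ring attached in step 4, the two halves joined in step 6.

Key step: step 6

Remark: the target is taken as the (2S,3R,2''S,3''R) isomer written in the SMILES (both C rings 2,3-trans); the ligand enantiomer in step 4 is assigned from the facial model for cyclic enones, and the other enantiomer would be used if the sense proved reversed.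

**Route**

Step 1
Reactants: 1 2',4',6'-trihydroxyacetophenone; 2 benzyl bromide
Product: 3 1-[4-(benzyloxy)-2,6-dihydroxyphenyl]ethan-1-one
Conditions: BnBr (1.0 equiv), K2CO3 (1.0 equiv), DMF, 0 °C to rt
Reagents that add atoms: benzyl bromide, BrCc1ccccc1
Why: Williamson ether synthesis with one equivalent of halide; the 4'-OH, para to the acetyl group, is the most acidic and least hindered phenol, so the 4'-monobenzyl ether should be the main product (no stereocentre).

Step 2
Reactants: 3 1-[4-(benzyloxy)-2,6-dihydroxyphenyl]ethan-1-one; 4 iodomethane
Product: 5 1-[4-(benzyloxy)-2-hydroxy-6-methoxyphenyl]ethan-1-one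
Conditions: MeI (1.1 equiv), K2CO3 (1.1 equiv), acetone, reflux
Reagents that add atoms: iodomethane, CI
Why: Williamson O-methylation; once one of the two equivalent ortho-hydroxyls is methylated, the other is locked in the hydrogen bond to the ketone and deactivated, so the reaction should stop at the monomethyl ether.

Step 3
Reactants: 5 1-[4-(benzyloxy)-2-hydroxy-6-methoxyphenyl]ethan-1-one; 6 N,N-dimethylformamide dimethyl acetal
Product: 8 7-(benzyloxy)-5-methoxy-4H-chromen-4-one, via enaminone 7 (not isolated)
Conditions: DMF-DMA (2 equiv), toluene, 100 °C; concentrate; conc. HCl, CH2Cl2, rt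
Reagents that add atoms: N,N-dimethylformamide dimethyl acetal, COC(OC)N(C)C
Why: Enaminone route to chromones; condensation of the acetyl CH3 with the amide acetal gives the β-dimethylamino enone, and acid then drives conjugate addition of the phenol and loss of dimethylamine (addition–elimination, 6-endo closure of the C ring), with both ethers inert.

Step 4
Reactants: 8 7-(benzyloxy)-5-methoxy-4H-chromen-4-one; 9 4-methoxyphenylboronic acid
Product: 10 (2S)-7-(benzyloxy)-5-methoxy-2-(4-methoxyphenyl)chroman-4-one
Conditions: Pd(OCOCF3)2 (5–10 mol %), (R)-4-tert-butyl-2-(pyridin-2-yl)-4,5-dihydrooxazole (6–12 mol %), NH4PF6 (30 mol %), H2O (5 equiv), ClCH2CH2Cl, 60 °C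
Reagents that add atoms: 4-methoxyphenylboronic acid, COc1ccc(B(O)O)cc1
Why: Pd(II)-catalysed enantioselective conjugate addition of an arylboronic acid to a chromone (transmetalation, enantiodetermining insertion of C2=C3 into the aryl–Pd bond, protonolysis of the Pd enolate); the tert-butyl oxazoline shields one face of the bound chromone, and the (R)-ligand should place the aryl group on the face of C2 that gives 2S.

Step 5
Reactants: 10 (2S)-7-(benzyloxy)-5-methoxy-2-(4-methoxyphenyl)chroman-4-one (2 equiv); 11 dichlorodimethylsilane (1 equiv)
Product: 13 dimethylbis{[(2S)-7-(benzyloxy)-5-methoxy-2-(4-methoxyphenyl)-2H-chromen-4-yl]oxy}silane, via lithium enolate 12 (not isolated)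
Conditions: LDA (2.05 equiv), THF, −78 °C; Me2SiCl2 (1.0 equiv), −78 to −20 °C; concentrate, toluene/hexane, filter under Ar; used crude
Reagents that add atoms: dichlorodimethylsilane, C[Si](C)(Cl)Cl
Why: Kinetic enolization and double O-silylation (silyl enol ether formation, two enolates per silicon); at low temperature the endocyclic C2–O bond lies near the nodal plane of the enolate π-system, so β-elimination (retro-oxa-Michael opening, which would scramble C2) should be slow relative to silylation, and C2 is untouched.

Step 6
Reactants: 13 dimethylbis{[(2S)-7-(benzyloxy)-5-methoxy-2-(4-methoxyphenyl)-2H-chromen-4-yl]oxy}silane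
Product: 14 (2S,2'S,3R,3'R)-7,7'-bis(benzyloxy)-5,5'-dimethoxy-2,2'-bis(4-methoxyphenyl)-[3,3'-bichromane]-4,4'-dione
Conditions: (NH4)2Ce(NO3)6 (2.2 equiv), NaHCO3 (4.4 equiv), MeCN/EtCN 6:1, −10 °C
Reagents that add atoms: none
Why: Cerium(IV) removes one electron from one enol ether (the most electron-rich π-system of 13, conjugated with the trioxygenated A ring); the radical cation bonds through C3 to C3'' of the second enol ether on the same silicon, a second electron is removed, and loss of the Me2Si unit unmasks both ketones, so the C3–C3'' bond and both C3 stereocentres arise in one operation. The closest known reaction type is the Ce(IV)-mediated oxidative coupling of dialkylsilyl bis-enol ethers of cyclic aryl ketones such as tetralones to 1,4-diketones, the tethered form of oxidative enolate dimerization. No ring of the target is closed; the bond forms through a transient seven-membered 1,3-dioxa-2-silacycle (C3–C4–O–Si–O–C4''–C3'', 7-endo-trig attack on the second enol ether) that is excised when silicon leaves. Each new stereocentre is controlled by its neighbouring C2 centre: bonding at C3 and at C3'' should occur on the face opposite the 4-methoxyphenyl group, giving 3R and 3''R from 2S and 2''S, which is also the like pairing the tether favours on its own, so substrate and tether are matched. The step needs one C–C coupling per tether without over-oxidation, desilylation or crossover, which the 1:1 intramolecular arrangement, the low temperature and the NaHCO3 buffer should secure. Because a tether carrying one 2S and one 2R unit can only give a separable meso-type diastereomer, the enantiomeric purity of the C2-symmetric product should exceed that of 10.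

Step 7
Reactants: 14 (2S,2'S,3R,3'R)-7,7'-bis(benzyloxy)-5,5'-dimethoxy-2,2'-bis(4-methoxyphenyl)-[3,3'-bichromane]-4,4'-dione
Product: 15 4',4''',5,5''-tetramethylchamaejasmin, (2S,2'S,3R,3'R)-7,7'-dihydroxy-5,5'-dimethoxy-2,2'-bis(4-methoxyphenyl)-[3,3'-bichromane]-4,4'-dione
Conditions: H2 (1 atm), 10% Pd/C, EtOAc/THF, rt
Reagents that add atoms: none
Why: Catalytic hydrogenolysis of the two aryl benzyl ethers; at 1 atm under neutral conditions these should cleave well before the ring C2–O bond or the aryl ketones react, and the absence of base keeps C2 and C3 from epimerizing.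

**Compound list**

1 | 2',4',6'-trihydroxyacetophenone | CC(=O)c1c(O)cc(O)cc1O | starting material
2 | benzyl bromide | BrCc1ccccc1 | starting material
3 | 1-[4-(benzyloxy)-2,6-dihydroxyphenyl]ethan-1-one | CC(=O)c1c(O)cc(OCc2ccccc2)cc1O | intermediate
4 | iodomethane | CI | starting material
5 | 1-[4-(benzyloxy)-2-hydroxy-6-methoxyphenyl]ethan-1-one | CC(=O)c1c(O)cc(OCc2ccccc2)cc1OC | intermediate
6 | N,N-dimethylformamide dimethyl acetal | COC(OC)N(C)C | starting material
7 | (E)-1-[4-(benzyloxy)-2-hydroxy-6-methoxyphenyl]-3-(dimethylamino)prop-2-en-1-one | CN(C)/C=C/C(=O)c1c(O)cc(OCc2ccccc2)cc1OC | intermediate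
8 | 7-(benzyloxy)-5-methoxy-4H-chromen-4-one | COc1cc(OCc2ccccc2)cc2occc(=O)c12 | intermediate
9 | 4-methoxyphenylboronic acid | COc1ccc(B(O)O)cc1 | starting material
10 | (2S)-7-(benzyloxy)-5-methoxy-2-(4-methoxyphenyl)chroman-4-one | COc1ccc([C@H]2Oc3cc(OCc4ccccc4)cc(OC)c3C(=O)C2)cc1 | intermediate
11 | dichlorodimethylsilane | C[Si](C)(Cl)Cl | starting material
12 | lithium (2S)-7-(benzyloxy)-5-methoxy-2-(4-methoxyphenyl)-2H-chromen-4-olate | COc1ccc([C@H]2Oc3cc(OCc4ccccc4)cc(OC)c3C(O[Li])=C2)cc1 | intermediate
13 | dimethylbis{[(2S)-7-(benzyloxy)-5-methoxy-2-(4-methoxyphenyl)-2H-chromen-4-yl]oxy}silane | COc1ccc([C@H]2Oc3cc(OCc4ccccc4)cc(OC)c3C(O[Si](C)(C)OC3=C[C@@H](c4ccc(OC)cc4)Oc4cc(OCc5ccccc5)cc(OC)c43)=C2)cc1 | intermediate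
14 | (2S,2'S,3R,3'R)-7,7'-bis(benzyloxy)-5,5'-dimethoxy-2,2'-bis(4-methoxyphenyl)-[3,3'-bichromane]-4,4'-dione | COc1ccc([C@H]2Oc3cc(OCc4ccccc4)cc(OC)c3C(=O)[C@@H]2[C@H]2C(=O)c3c(OC)cc(OCc4ccccc4)cc3O[C@@H]2c2ccc(OC)cc2)cc1 | intermediate
15 | 4',4''',5,5''-tetramethylchamaejasmin | COc1ccc([C@H]2Oc3cc(O)cc(OC)c3C(=O)[C@@H]2[C@H]2C(=O)c3c(OC)cc(O)cc3O[C@@H]2c2ccc(OC)cc2)cc1 | target

**Step count**

Total steps: 7. Longest linear sequence: 7 (two molecules of 10 enter step 5).

**Steps most likely to fail**

Step 6. The oxidation may run past the coupling stage (loss of the C2 hydrogen and dehydrogenation towards the flavone). The Si–O bonds may also break before the C–C bond forms, returning monomeric ketone, or bonding at C3 may be poorly face-selective. The fallback sets out from 10 and drops both the tether and the outer-sphere oxidant. The lithium enolate 12 is generated with LDA in THF at −78 °C and coupled intermolecularly by inner-sphere copper(II) oxidation (anhydrous CuCl2 in DMF, −78 to −40 °C; oxidative dimerization of a ketone enolate). The C2 aryl groups remain the controlling element, and the route is rejoined at 14. No compound outside the list is made on this way: none (F0).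

Step 5. The lithium enolate may undergo β-elimination (retro-oxa-Michael opening of the pyranone ring) during the slower second silylation, which would erase the C2 configuration. The bis-enol ether may also hydrolyse on handling. The fallback sets out from 10 and avoids any metal enolate by soft enolization: i-Pr2Si(OTf)2 (0.5 equiv) and Et3N in CH2Cl2 at 0 °C to rt should give diisopropylbis{[(2S)-7-(benzyloxy)-5-methoxy-2-(4-methoxyphenyl)-2H-chromen-4-yl]oxy}silane F1. This more robust tethered bis-enol ether should tolerate filtration through deactivated silica. Oxidation with (NH4)2Ce(NO3)6/NaHCO3 in MeCN/EtCN at −10 °C then rejoins the route at 14.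

Step 4. Insertion may be sluggish with the electron-rich 5,7-dialkoxychromone, so that protodeboronation and biaryl formation consume the boronic acid, or the facial selectivity may be insufficient. The fallback sets out from 5. Claisen–Schmidt condensation with 4-methoxybenzaldehyde (KOH, EtOH, rt) should give (E)-1-[4-(benzyloxy)-2-hydroxy-6-methoxyphenyl]-3-(4-methoxyphenyl)prop-2-en-1-one F2. Oxa-Michael cyclization (NaOAc, EtOH, reflux) should then give racemic 7-(benzyloxy)-5-methoxy-2-(4-methoxyphenyl)chroman-4-one F3. Preparative chromatography on a chiral stationary phase resolves F3, and the 2S enantiomer rejoins the route at 10. The 2R enantiomer can be re-equilibrated through the chalcone under the cyclization conditions and recycled.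

**Further compounds**

F0 | step 6 | none | none
F1 | step 5 | diisopropylbis{[(2S)-7-(benzyloxy)-5-methoxy-2-(4-methoxyphenyl)-2H-chromen-4-yl]oxy}silane | COc1ccc([C@H]2Oc3cc(OCc4ccccc4)cc(OC)c3C(O[Si](C(C)C)(C(C)C)OC3=C[C@@H](c4ccc(OC)cc4)Oc4cc(OCc5ccccc5)cc(OC)c43)=C2)cc1
F2 | step 4 | (E)-1-[4-(benzyloxy)-2-hydroxy-6-methoxyphenyl]-3-(4-methoxyphenyl)prop-2-en-1-one | COc1ccc(/C=C/C(=O)c2c(O)cc(OCc3ccccc3)cc2OC)cc1
F3 | step 4 | racemic 7-(benzyloxy)-5-methoxy-2-(4-methoxyphenyl)chroman-4-one | COc1ccc(C2Oc3cc(OCc4ccccc4)cc(OC)c3C(=O)C2)cc1
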